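**Plan**

- Numbering: ring A is the styryl-bearing dihydrobenzofuran (O1, C2, C3, C3a–C7a). Ring B is the other one (O1', C2', C3', C3a'–C7a'). They are joined C3–C4', and these locants are kept for all intermediates.
- Enabling feature: the central benzene carries three neighbouring substituents, C3 on C4', C3' on C3a' and O1' on C7a', with a further oxygen on C6'. A 3,5-dialkoxybenzyne gives exactly this pattern when it takes up a carbon nucleophile and an acyl group on adjacent carbons.
- Cuts, in retrosynthetic order: six O–Me bonds, then the C5–vinyl bond (Heck), C2'–C3' (carbene C–H insertion) and O1–C2 (benzylic etherification). C3–C4' and C3a'–C3' are then cut together (aryne acyl-alkylation), which leaves a silylaryl triflate and a 2-aryl-1,3-diketone.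
- Forward: all core carbons are joined before any ring is made. Ring A closes first, ring B second, and the stilbene arm comes last.
- Stereochemistry:
  - C3 (S) is set by dynamic kinetic transfer hydrogenation with an (R,R)-Ru catalyst, and C2 (S) forms trans to it on ring closure.
  - C3' (S) is set by the chiral Rh2 carboxylate; C2' forms cis (R) and is acid-equilibrated to trans (S).
  - The E-alkene comes from the Heck reaction.

Key step: step 9

Assumption: Rh2(S-PTAD)4 is taken to give the 3'S sense of insertion by analogy with simpler 2-(benzyloxy)benzophenone-derived carbenes; if the sense is opposite, Rh2(R-PTAD)4 is used and nothing else changes.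

**Route**

Step 1
Reactants: 1 phloroglucinol; 2 4-methoxybenzyl chloride (2 equiv)
Product: 3 3,5-bis(4-methoxybenzyloxy)phenol
Conditions: K2CO3, DMF, rt to 50 °C
Reagents that add atoms: none
Why: Williamson ether synthesis on the threefold-symmetric triphenol should give the bis-ether statistically, the symmetry makes both ether positions equivalent, and the mono- and tris-ethers are removed by chromatography.

Step 2
Reactants: 3 3,5-bis(4-methoxybenzyloxy)phenol
Product: 4 2-bromo-3,5-bis(4-methoxybenzyloxy)phenol
Conditions: NBS, CH2Cl2, −78 °C to 0 °C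
Reagents that add atoms: N-bromosuccinimide, O=C1CCC(=O)N1Br
Why: Electrophilic aromatic bromination should strike the triply oxygenated ring rather than the anisyl rings, at the site between OH and one ether, because the alternative site is walled in by two bulky benzylic ethers and the hydroxyl group guides NBS in a non-polar solvent.

Step 3
Reactants: 4 2-bromo-3,5-bis(4-methoxybenzyloxy)phenol
Product: 7 3,5-bis(4-methoxybenzyloxy)-2-(trimethylsilyl)phenyl trifluoromethanesulfonate, via aryl trimethylsilyl ether 5 (not isolated), via lithium 2-silylphenoxide 6 (not isolated)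
Conditions: HMDS, THF, 70 °C, evaporation; n-BuLi, THF, −78 °C; Tf2O, −78 °C to rt
Reagents that add atoms: hexamethyldisilazane, C[Si](C)(C)N[Si](C)(C)C; trifluoromethanesulfonic anhydride, O=S(=O)(OS(=O)(=O)C(F)(F)F)C(F)(F)F
Why: O-silylation, bromine–lithium exchange, retro-Brook O-to-C silyl migration and triflation form the standard entry to ortho-silylaryl triflates, and the exchange at −78 °C outruns deprotonation of the benzylic ethers.

Step 4
Reactants: 8 2-hydroxyphenylacetic acid
Product: 9 5-bromo-2-hydroxyphenylacetic acid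
Conditions: NBS, MeCN, 0 °C
Reagents that add atoms: N-bromosuccinimide, O=C1CCC(=O)N1Br
Why: Electrophilic aromatic bromination para to the free phenol, the strongest director on the ring, places the halogen on the carbon that becomes C5.

Step 5
Reactants: 9 5-bromo-2-hydroxyphenylacetic acid
Product: 11 2-(5-bromo-2-hydroxyphenyl)-N-methoxy-N-methylacetamide, via acyl imidazolide 10 (not isolated)
Conditions: CDI, THF, rt; then MeNHOMe·HCl, rt
Reagents that add atoms: N,O-dimethylhydroxylamine hydrochloride, CNOC.Cl; 1,1'-carbonyldiimidazole, O=C(n1ccnc1)n1ccnc1 (its atoms remain only in 10)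
Why: Amide coupling through the acyl imidazolide gives the Weinreb amide, and any benzofuranone formed by the neighbouring phenol is opened by the same amine to the same product.

Step 6
Reactants: 11 2-(5-bromo-2-hydroxyphenyl)-N-methoxy-N-methylacetamide
Product: 12 2-[5-bromo-2-(methoxymethoxy)phenyl]-N-methoxy-N-methylacetamide
Conditions: MOMCl, K2CO3, acetone, rt
Reagents that add atoms: chloromethyl methyl ether, COCCl
Why: O-alkylation of the phenoxide (Williamson type) installs a MOM acetal that withstands the Grignard reagent, the lithium amide and fluoride and leaves later under mild acid.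

Step 7
Reactants: 12 2-[5-bromo-2-(methoxymethoxy)phenyl]-N-methoxy-N-methylacetamide; 13 4-methoxyphenylmagnesium bromide
Product: 14 2-[5-bromo-2-(methoxymethoxy)phenyl]-1-(4-methoxyphenyl)ethanone
Conditions: THF, 0 °C; cold 1 M HCl
Reagents that add atoms: none
Why: In the Weinreb ketone synthesis the chelated tetrahedral adduct prevents over-addition, and an aryl Grignard reagent does not exchange with the aryl bromide at 0 °C.

Step 8
Reactants: 14 2-[5-bromo-2-(methoxymethoxy)phenyl]-1-(4-methoxyphenyl)ethanone; 15 3,5-dimethoxybenzoyl chloride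
Product: 16 2-[5-bromo-2-(methoxymethoxy)phenyl]-1-(3,5-dimethoxyphenyl)-3-(4-methoxyphenyl)propane-1,3-dione (enolisable, no fixed configuration)
Conditions: LiN(SiMe3)2 (2.1 equiv), THF–toluene, −78 °C; 15, −78 °C to rt; cold 1 M HCl
Reagents that add atoms: none
Why: C-acylation of the lithium enolate with an aroyl chloride (crossed Claisen type) is a standard route to 1,3-diketones, and the second equivalent of base stores the more acidic product as its enolate so that it is not acylated again.

Step 9
Reactants: 7 3,5-bis(4-methoxybenzyloxy)-2-(trimethylsilyl)phenyl trifluoromethanesulfonate; 16 2-aryl-1,3-diketone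
Product: 19 keto-benzophenone 2-[5-bromo-2-(methoxymethoxy)phenyl]-2-[2-(3,5-dimethoxybenzoyl)-3,5-bis(4-methoxybenzyloxy)phenyl]-1-(4-methoxyphenyl)ethanone (C3 labile), via aryne 17 (not isolated), via benzocyclobutenoxide 18 (not isolated)
Conditions: CsF (3 equiv), MeCN, 80 °C; aqueous work-up
Reagents that add atoms: none
Why: Fluoride removes the silyl group of 7 and triflate departs to give aryne 17; the caesium enolate of 16 adds through C3 to C4', the aryl anion thus placed on C3a' closes 4-exo-trig onto the neighbouring aroyl carbonyl to give benzocyclobutenoxide 18, and cleavage of its strained C3–C3' bond releases the diaryl-stabilised enolate of 19, so the net result is insertion of the aryne into the C3–C3' bond and no ring survives. The closest known reaction is the acyl-alkylation of arynes with β-keto esters and 1,3-diketones, which is documented for 3,5-dialkoxyarynes and for α-aryl β-dicarbonyl partners. Site selectivity on the aryne is needed and is secured by the ether oxygen next to the triple bond, whose inductive pull distorts the aryne and places the developing charge on C3a', so that carbon attack occurs at the remote C4'. Acyl selectivity is needed as well and rests on electronics: the 3,5-dimethoxybenzoyl carbonyl feels two weakly withdrawing meta-methoxy groups, whereas the 4-methoxybenzoyl carbonyl is deactivated as a vinylogous ester. C3 is created as a readily enolised, configurationally labile centre, so no stereocontrol is asked of this step. The aryl bromide, the MOM acetal and the benzylic ethers are inert to CsF in MeCN, and the ether on C7a' already carries C2' and its aryl group.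

Step 10
Reactants: 19 keto-benzophenone
Product: 20 (2R,3S)-alcohol, 2-[5-bromo-2-(methoxymethoxy)phenyl]-2-[2-(3,5-dimethoxybenzoyl)-3,5-bis(4-methoxybenzyloxy)phenyl]-1-(4-methoxyphenyl)ethanol (carbinol carbon C2 = R, diarylmethine C3 = S)
Conditions: RuCl[(R,R)-TsDPEN](p-cymene) (5 mol %), HCO2H–Et3N (5:2), DMF, 40 °C
Reagents that add atoms: none
Why: Proposed new method: Noyori–Ikariya asymmetric transfer hydrogenation with dynamic kinetic resolution is established for α-aryl cyclic ketones (2-aryltetralones, isoflavanones) and α-substituted β-keto esters but not for an acyclic α,α-diaryl ketone, and it should extend here because the C3–H, flanked by the ketone and two aryl rings, exchanges quickly under Et3N, the (R,R)-catalyst delivers hydride to the Si face of the aryl ketone (CH/π contact with the anisyl ring) to fix C2 as R, and in the Felkin–Anh arrangement the much bulkier ortho-aroylated central ring stands anti to the incoming hydride so that the 3S enantiomer is reduced faster and the 3R enantiomer drains into it, while the doubly ortho-substituted, donor-deactivated benzophenone carbonyl is not touched.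

Step 11
Reactants: 20 (2R,3S)-alcohol
Product: 21 (2S,3S)-trans-5-bromo-3-[2-(3,5-dimethoxybenzoyl)-3,5-bis(4-methoxybenzyloxy)phenyl]-2-(4-methoxyphenyl)-2,3-dihydrobenzofuran (ring A closed)
Conditions: p-TsOH·H2O (0.2 equiv), MeOH–CH2Cl2, rt to 40 °C
Reagents that add atoms: none
Why: Acid-catalysed acetal cleavage frees O1 and ionises the para-methoxybenzylic alcohol, and 5-exo capture of the cation (SN1-type benzylic etherification) places the anisyl group at C2 trans to the bulky aryl group on the untouched C3 (2S), the same isomer that displacement of the 2R alcohol with inversion would give, while catalytic TsOH leaves the two aryl PMB ethers in place.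

Step 12
Reactants: 21 ring-A ketone
Product: 22 hydrazone of 21 at C3' (E/Z mixture, 2S,3S)
Conditions: N2H4·H2O (excess), AcOH (cat.), n-BuOH, 120 °C, sealed tube
Reagents that add atoms: hydrazine hydrate, NN.O
Why: Hydrazone condensation at the only carbonyl left is forced by excess hydrazine, acid catalysis and heat, conditions to which the ethers, the aryl bromide and ring A are indifferent.

Step 13
Reactants: 22 hydrazone
Product: 24 (2S,3S,2'R,3'S)-bis-dihydrobenzofuran with cis ring B, C5–Br and a 4-methoxybenzyl ether on O6', via diaryldiazomethane 23 (not isolated)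
Conditions: MnO2, CH2Cl2, rt, filtration; Rh2(S-PTAD)4 (1 mol %), CH2Cl2, 0 °C
Reagents that add atoms: none
Why: Oxidation of the hydrazone gives the diaryldiazomethane, and its donor/donor rhodium carbene undergoes 1,5-C–H insertion into the activated O1'–CH2 group to close the five-membered ring B, the chiral carboxylate catalyst fixing C3' as S and the compact concerted transition state giving the cis isomer (C2' R), while A1,3 strain keeps C3–H rather than C2–H of ring A turned toward the carbene.

Step 14
Reactants: 24 cis-ring-B compound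
Product: 25 (2S,3S,2'S,3'S)-bromophenol with both rings trans and free C6'–OH
Conditions: TFA (10 vol %), pentamethylbenzene (3 equiv), CH2Cl2, 0 °C, short contact time
Reagents that add atoms: none
Why: TFA reversibly ionises the C2'–O1' bond through the para-methoxybenzylic cation so that C2' equilibrates to the more stable trans isomer (2'S) with C3' untouched (acid-mediated epimerisation of 2-aryl-2,3-dihydrobenzofurans), and the same acid cleaves the last PMB ether, whose cation is removed by Friedel–Crafts capture with pentamethylbenzene.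

Step 15
Reactants: 25 bromophenol; 26 3,5-dimethoxystyrene
Product: 27 hexa-O-methyl ether of the target (E-stilbene, free C6'–OH)
Conditions: Pd(OAc)2, P(o-tol)3, K2CO3, DMF, 110 °C
Reagents that add atoms: none
Why: In the Mizoroki–Heck reaction, oxidative addition of zerovalent palladium into C5–Br, syn insertion at the unsubstituted styrene terminus and syn β-hydride elimination give the E-alkene, and the basic, acid-free medium tolerates the phenol and leaves the four stereocentres untouched.

Step 16
Reactants: 27 hexamethyl ether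
Product: 28 trans-diptoindonesin B, (2S,3S,2'S,3'S), E-alkene
Conditions: BBr3 (excess), CH2Cl2, −78 °C to rt, exclusion of light; ice-water
Reagents that add atoms: none
Why: Lewis-acid cleavage of aryl methyl ethers with BBr3, the usual last operation on permethylated resveratrol oligomers, removes all six methyl groups, and any reversible opening of the C2–O1 or C2'–O1' bond recloses to the trans rings already present.

**Compound list**

1 | phloroglucinol | Oc1cc(O)cc(O)c1 | starting material
2 | 4-methoxybenzyl chloride | COc1ccc(CCl)cc1 | starting material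
3 | 3,5-bis(4-methoxybenzyloxy)phenol | COc1ccc(COc2cc(O)cc(OCc3ccc(OC)cc3)c2)cc1 | intermediate
4 | 2-bromo-3,5-bis(4-methoxybenzyloxy)phenol | COc1ccc(COc2cc(O)c(Br)c(OCc3ccc(OC)cc3)c2)cc1 | intermediate
5 | [2-bromo-3,5-bis(4-methoxybenzyloxy)phenoxy]trimethylsilane | COc1ccc(COc2cc(O[Si](C)(C)C)c(Br)c(OCc3ccc(OC)cc3)c2)cc1 | intermediate
6 | lithium 3,5-bis(4-methoxybenzyloxy)-2-(trimethylsilyl)phenoxide | [Li+].COc1ccc(COc2cc([O-])c([Si](C)(C)C)c(OCc3ccc(OC)cc3)c2)cc1 | intermediate
7 | 3,5-bis(4-methoxybenzyloxy)-2-(trimethylsilyl)phenyl trifluoromethanesulfonate | COc1ccc(COc2cc(OCc3ccc(OC)cc3)c([Si](C)(C)C)c(OS(=O)(=O)C(F)(F)F)c2)cc1 | intermediate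
8 | 2-hydroxyphenylacetic acid | O=C(O)Cc1ccccc1O | starting material
9 | 5-bromo-2-hydroxyphenylacetic acid | O=C(O)Cc1cc(Br)ccc1O | intermediate
10 | 2-(5-bromo-2-hydroxyphenyl)-1-(imidazol-1-yl)ethanone | O=C(Cc1cc(Br)ccc1O)n1ccnc1 | intermediate
11 | 2-(5-bromo-2-hydroxyphenyl)-N-methoxy-N-methylacetamide | CON(C)C(=O)Cc1cc(Br)ccc1O | intermediate
12 | 2-[5-bromo-2-(methoxymethoxy)phenyl]-N-methoxy-N-methylacetamide | CON(C)C(=O)Cc1cc(Br)ccc1OCOC | intermediate
13 | 4-methoxyphenylmagnesium bromide | COc1ccc([Mg]Br)cc1 | starting material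
14 | 2-[5-bromo-2-(methoxymethoxy)phenyl]-1-(4-methoxyphenyl)ethanone | COc1ccc(C(=O)Cc2cc(Br)ccc2OCOC)cc1 | intermediate
15 | 3,5-dimethoxybenzoyl chloride | COc1cc(OC)cc(C(=O)Cl)c1 | starting material
16 | 2-[5-bromo-2-(methoxymethoxy)phenyl]-1-(3,5-dimethoxyphenyl)-3-(4-methoxyphenyl)propane-1,3-dione | COc1ccc(C(=O)C(c2cc(Br)ccc2OCOC)C(=O)c2cc(OC)cc(OC)c2)cc1 | intermediate
17 | 3,5-bis(4-methoxybenzyloxy)benzyne | COc1ccc(COC2=CC(OCc3ccc(OC)cc3)=CC#C2)cc1 | intermediate
18 | caesium benzocyclobutenoxide (four-membered ring C3–C4'–C3a'–C3') | [Cs+].[O-]C1(c2cc(OC)cc(OC)c2)c2c(OCc3ccc(OC)cc3)cc(OCc3ccc(OC)cc3)cc2C1(C(=O)c1ccc(OC)cc1)c1cc(Br)ccc1OCOC | intermediate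
19 | keto-benzophenone (C3 labile) | COc1ccc(C(=O)C(c2cc(Br)ccc2OCOC)c2cc(OCc3ccc(OC)cc3)cc(OCc3ccc(OC)cc3)c2C(=O)c2cc(OC)cc(OC)c2)cc1 | intermediate
20 | (2R,3S)-alcohol | COc1ccc([C@H](O)[C@H](c2cc(Br)ccc2OCOC)c2cc(OCc3ccc(OC)cc3)cc(OCc3ccc(OC)cc3)c2C(=O)c2cc(OC)cc(OC)c2)cc1 | intermediate
21 | (2S,3S)-trans ring-A ketone | COc1ccc([C@H]2Oc3ccc(Br)cc3[C@@H]2c2cc(OCc3ccc(OC)cc3)cc(OCc3ccc(OC)cc3)c2C(=O)c2cc(OC)cc(OC)c2)cc1 | intermediate
22 | hydrazone of 21 | COc1ccc([C@H]2Oc3ccc(Br)cc3[C@@H]2c2cc(OCc3ccc(OC)cc3)cc(OCc3ccc(OC)cc3)c2C(=NN)c2cc(OC)cc(OC)c2)cc1 | intermediate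
23 | diaryldiazomethane | COc1ccc([C@H]2Oc3ccc(Br)cc3[C@@H]2c2cc(OCc3ccc(OC)cc3)cc(OCc3ccc(OC)cc3)c2C(=[N+]=[N-])c2cc(OC)cc(OC)c2)cc1 | intermediate
24 | (2S,3S,2'R,3'S)-bis-dihydrobenzofuran, ring B cis, O6'-PMB | COc1ccc([C@H]2Oc3ccc(Br)cc3[C@@H]2c2cc(OCc4ccc(OC)cc4)cc3c2[C@H](c2cc(OC)cc(OC)c2)[C@H](c2ccc(OC)cc2)O3)cc1 | intermediate
25 | (2S,3S,2'S,3'S)-bromophenol, both rings trans | COc1ccc([C@H]2Oc3ccc(Br)cc3[C@@H]2c2cc(O)cc3c2[C@H](c2cc(OC)cc(OC)c2)[C@@H](c2ccc(OC)cc2)O3)cc1 | intermediate
26 | 3,5-dimethoxystyrene | C=Cc1cc(OC)cc(OC)c1 | starting material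
27 | hexa-O-methyl trans-diptoindonesin B (free C6'–OH) | COc1ccc([C@H]2Oc3ccc(/C=C/c4cc(OC)cc(OC)c4)cc3[C@@H]2c2cc(O)cc3c2[C@H](c2cc(OC)cc(OC)c2)[C@@H](c2ccc(OC)cc2)O3)cc1 | intermediate
28 | trans-diptoindonesin B | Oc1ccc([C@H]2Oc3ccc(/C=C/c4cc(O)cc(O)c4)cc3[C@@H]2c2cc(O)cc3c2[C@H](c2cc(O)cc(O)c2)[C@@H](c2ccc(O)cc2)O3)cc1 | target

**Step count**

Total step count: 16. Longest linear sequence: 13 steps (steps 4–8, then 9–16, from 2-hydroxyphenylacetic acid).

**Steps most likely to fail**

Step 10. The catalyst may discriminate poorly between the two aryl groups on C3, or hydride transfer to the hindered, electron-rich ketone may be slow.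
- The fallback starts from 19 and runs the same catalyst-controlled reduction to full conversion without relying on the dynamic element, so only C2 is fixed and both C3 epimers are reduced.
- Alcohol 20 is separated by chromatography from the (2R,3R)-alcohol F1.
- F1 is oxidised back to 19 with Dess–Martin periodinane, C3 racemises again on contact with Et3N, and the material is recycled.
- The route is rejoined at 20.

Step 9. The acyl group may transfer to the wrong carbonyl, or the aryl anion may be protonated early and give plain α-arylation.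
- The fallback starts from Weinreb amide 12. C-acylation with 15 and LiN(SiMe3)2 gives the β-keto Weinreb amide F2, which offers the aryl anion a single ketone beside a much less electrophilic amide.
- Reaction of F2 with 7 and CsF in MeCN gives the acyl-alkylation product F3, forming the same two bonds.
- i-Bu2AlH at −78 °C gives the diarylacetaldehyde F4, and addition of 13 at −78 °C gives the stereorandom alcohol F5.
- Dess–Martin oxidation returns to the route at 19. It would also restore the diaryl ketone if hydride had touched it.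

Step 12. Condensation may be slow or absent at a carbonyl shielded by two ortho substituents, with azine formation on prolonged heating.
- The fallback starts from 21. Thionation with Lawesson's reagent in toluene at 100 °C gives the thioketone F6.
- The longer and far more electrophilic C=S bond of F6 condenses with hydrazine hydrate at room temperature.
- The route is rejoined at 22.

**Further compounds**

F1 | step 10 | (2R,3R)-alcohol, C3 epimer of 20 | COc1ccc([C@H](O)[C@@H](c2cc(Br)ccc2OCOC)c2cc(OCc3ccc(OC)cc3)cc(OCc3ccc(OC)cc3)c2C(=O)c2cc(OC)cc(OC)c2)cc1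
F2 | step 9 | 2-[5-bromo-2-(methoxymethoxy)phenyl]-3-(3,5-dimethoxyphenyl)-N-methoxy-N-methyl-3-oxopropanamide | CON(C)C(=O)C(c1cc(Br)ccc1OCOC)C(=O)c1cc(OC)cc(OC)c1
F3 | step 9 | 2-[5-bromo-2-(methoxymethoxy)phenyl]-2-[2-(3,5-dimethoxybenzoyl)-3,5-bis(4-methoxybenzyloxy)phenyl]-N-methoxy-N-methylacetamide | CON(C)C(=O)C(c1cc(Br)ccc1OCOC)c1cc(OCc2ccc(OC)cc2)cc(OCc2ccc(OC)cc2)c1C(=O)c1cc(OC)cc(OC)c1
F4 | step 9 | 2-[5-bromo-2-(methoxymethoxy)phenyl]-2-[2-(3,5-dimethoxybenzoyl)-3,5-bis(4-methoxybenzyloxy)phenyl]acetaldehyde | O=CC(c1cc(Br)ccc1OCOC)c1cc(OCc2ccc(OC)cc2)cc(OCc2ccc(OC)cc2)c1C(=O)c1cc(OC)cc(OC)c1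
F5 | step 9 | stereorandom alcohol (all stereoisomers of 20) | COc1ccc(C(O)C(c2cc(Br)ccc2OCOC)c2cc(OCc3ccc(OC)cc3)cc(OCc3ccc(OC)cc3)c2C(=O)c2cc(OC)cc(OC)c2)cc1
F6 | step 12 | (2S,3S)-thioketone corresponding to 21 | COc1ccc([C@H]2Oc3ccc(Br)cc3[C@@H]2c2cc(OCc3ccc(OC)cc3)cc(OCc3ccc(OC)cc3)c2C(=S)c2cc(OC)cc(OC)c2)cc1
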